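Early on, the gamma and theta runs lay down target fast and then fall onto a slow tail, whereas the eta run shows no such tail, reading 197.8 mM at 24 h and 200.6 mM at 97 h on a charge of 200 mM: by 12 h the gamma run already holds 70.7 mM, well beyond two percent of its charge, so these readings put no number on the outset orders, and this reply to your quick question commits a number for the beta run.

| flask | substrate | free catalyst | time |
|---|---|---|---|
| gamma | 200 mM | 4.00 mM |  |
| theta | 400 mM | 4.00 mM |  |
| eta | 200 mM | 8.00 mM |  |
| beta | 700 mM | 4.00 mM | 97 h |

| run | time / h | [target] / mM |
|---|---|---|
| gamma run | 12 | 70.7 |
| gamma run | 24 | 87.9 |
| gamma run | 36 | 98.9 |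
| gamma run | 48 | 104.9 |
| gamma run | 61 | 111.6 |
| gamma run | 73 | 115.5 |
| gamma run | 85 | 120.2 |
| gamma run | 97 | 122.3 |
| theta run | 12 | 77.9 |
| theta run | 24 | 97.7 |
| theta run | 36 | 112.8 |
| theta run | 48 | 127.6 |
| theta run | 61 | 143.2 |
| theta run | 73 | 156.0 |
| theta run | 85 | 169.0 |
| theta run | 97 | 179.6 |
| eta run | 12 | 183.7 |
| eta run | 24 | 197.8 |
| eta run | 36 | 199.3 |
| eta run | 48 | 199.5 |
| eta run | 61 | 199.0 |
| eta run | 73 | 200.4 |
| eta run | 85 | 200.8 |
| eta run | 97 | 200.6 |

(each reading ± 0.6 mM)

- Overall: substrate -> target, with free catalyst as catalyst.
- Constant volume, constant temperature.
- Readings of a species count what is bound in complexes too.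
- An order is taken over about fifteen percent of the charge, up and down.

* reaction order in [substrate] at the outset, round the charge of the gamma run, defined at two percent of the substrate turned into target (one fixed amount of target, the same in the runs compared)
* reaction order in [free catalyst] at the outset, round the charge of the gamma run, defined at two percent of the substrate turned into target
* target in the beta run at 97 h, as a share of the substrate charged

The tail, taken as first order in the substrate left and read in the theta run, has the constant

ln(272 mM / 220 mM) / 49.0 h = 0.00432 h⁻¹

Over 97 h this tail shrinks the substrate by a factor 1.52, so carrying the substrate left back to zero time gives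

charge − substrate left × 1.52: gamma 81.8 mM, theta 64.8 mM

Each of these is a burst yield, the target standing above the tail carried back to zero time, in the field's terms the total turnover of the catalyst counted in mM of target. The yield in the theta run is smaller than in the gamma run, at twice the charge. The beta run has the catalyst charge of both, so the yield is carried along in substrate, with the reciprocal yield taken as straight in substrate, a choice that two points cannot test:

reciprocal in beta = reciprocal in theta + (reciprocal in theta − reciprocal in gamma) × (substrate in beta − substrate in theta) / (substrate in theta − substrate in gamma)

With the charges as substrate, this gives 49.4 mM. The burst itself consumes substrate, so that answer goes back in, with each run's substrate now its charge less half its yield: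

gamma 159 mM, theta 368 mM, beta 675 mM, so the beta yield is 49.6 mM

The tail then acts on the rest of the beta charge:

target at 97 h = 272 mM, which is 38.9% of the charge

The forecast, made from the same runs, gives 1 for the substrate order and 1.05 for the free-catalyst order, holding that “the rate is about first order in substrate and slightly above first order in catalyst”, and 39.5% for the beta run, higher than the reckoning here. The simulation gives 0.55 and 1.9 for the two orders and 39.0% for the beta run.

    free catalyst + substrate ⇌ catalyst-substrate complex, settled at all times (1.650 M⁻¹)
    catalyst-substrate complex + free catalyst → target + 2 free catalyst (3924 M⁻¹ h⁻¹)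
    free catalyst + substrate → spent catalyst + substrate (0.5112 M⁻¹ h⁻¹)
    substrate → target (0.004356 h⁻¹)

The burst in the beta run ends at a yield reckoned at 49.6 mM, against 81.8 mM reckoned for the gamma run, because free catalyst meeting substrate turns into spent catalyst. The beta run with that step taken away reaches >99.9% of its charge at 97 h instead of 39.0%. In the beta run as it stands, the reckoned burst yield is 18.1% of the 273 mM of target at 97 h, and the step costs 61 percentage points, which is 100% of what is missing.

(The readings were computed from invented constants, and the scatter is random.)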